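**Plan**
- The retrosynthesis first cuts the depside ester C–O bond between the ring A carboxyl and the 4-oxygen of the orsellinic acid ring B. It then cuts the ring A C6–CH2 bond of the 2-oxononyl chain.
- The second cut is possible because C6 is the only ring A carbon ortho to the carboxyl-bearing C1 that still holds hydrogen (C2 carries oxygen). The chain ketone oxygen also lies within reach of the carboxyl carbon for a six-membered lactone.
- Forward, a 2-benzyloxy-4-methoxybenzoic acid and an octanoyl sulfoxonium ylide are joined by rhodium-catalysed C–H acylmethylation. The keto acid closes in the same flask to a 3-heptylisocoumarin, the only ring the route builds.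
- Hydroxide reopens the lactone, the ketone is masked as a dioxolane while the acid is held as an allyl ester, and the freed acid is esterified with the 4-hydroxyl of benzyl orsellinate.
- Ketal hydrolysis and hydrogenolysis of both benzyl groups finish the synthesis. The target has no stereocentre and none is created.

Key step: step 3

Remark: orsellinic acid is taken as commercial, and the keto depside is assumed to tolerate neutral and dilute-acid handling, as an aryl ester next to a ketone of this kind is an isolable compound class.

**Step 1**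
Reactants: 1 2-hydroxy-4-methoxybenzoic acid
Product: 3 2-(benzyloxy)-4-methoxybenzoic acid, via benzyl 2-(benzyloxy)-4-methoxybenzoate 2 (not isolated)
Conditions: BnBr (2.2 equiv), K2CO3, DMF, 60 °C; then KOH, MeOH/H2O, 70 °C; HCl to pH 2
Reagents that add atoms: benzyl bromide, BrCc1ccccc1; potassium hydroxide, [K+].[OH-]
Why: Williamson O-benzylation of the phenol and SN2 alkylation of the carboxylate should give diester 2, and saponification then cleaves only the benzyl ester because a benzyl aryl ether is inert to hydroxide.

**Step 2**
Reactants: 4 trimethylsulfoxonium iodide; 5 octanoyl chloride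
Product: 7 1-[dimethyl(oxo)-λ6-sulfanylidene]nonan-2-one, via dimethylsulfoxonium methylide 6 (not isolated)
Conditions: 4 (3 equiv), KOtBu (3 equiv), THF, reflux; then 5 (1 equiv), 0 °C to rt
Reagents that add atoms: none
Why: Deprotonation gives the Corey–Chaykovsky methylide 6, which is acylated at carbon by the acid chloride, and a second equivalent of 6 removes the acidic proton of the acylsulfoxonium salt to leave the carbonyl-stabilised ylide (standard acylation of dimethylsulfoxonium methylide).

**Step 3**
Reactants: 3 2-(benzyloxy)-4-methoxybenzoic acid; 7 1-[dimethyl(oxo)-λ6-sulfanylidene]nonan-2-one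
Product: 9 8-(benzyloxy)-3-heptyl-6-methoxy-1H-isochromen-1-one, via 2-(benzyloxy)-4-methoxy-6-(2-oxononyl)benzoic acid 8 (not isolated)
Conditions: [Cp*RhCl2]2 (cat.), AgSbF6 (cat.), NaOAc, HFIP, 80 °C
Reagents that add atoms: none
Why: Acetate-assisted concerted metalation–deprotonation by the carboxylate-bound Cp*Rh centre (trivalent rhodium) should cleave the C6–H bond of 3 to a five-membered rhodacycle. Ylide 7 binds through carbon and loses dimethyl sulfoxide to a rhodium carbene, which inserts into the Rh–aryl bond, and protonolysis releases keto acid 8 and the catalyst. The carboxyl oxygen of 8 then adds to the ketone carbon (6-exo-trig, C–O bond formation) and loss of water, helped by the acidic fluorinated solvent, closes the pyranone ring of 9. The closest known reaction type is the Cp*Rh-catalysed carboxylate-directed ortho C–H acylmethylation and annulation of benzoic acids with sulfoxonium ylides to 3-substituted isocoumarins. No stereocentre is formed. The step needs site selectivity and a single insertion, and both are secured because C6 carries the only hydrogen ortho to the carboxyl, C2 being occupied by the benzyloxy group; any 8 that fails to close is not lost, since step 4 converts lactone and keto acid alike into carboxylate 10.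

**Step 4**
Reactants: 9 8-(benzyloxy)-3-heptyl-6-methoxy-1H-isochromen-1-one
Product: 11 allyl 2-(benzyloxy)-4-methoxy-6-(2-oxononyl)benzoate, via potassium 2-(benzyloxy)-4-methoxy-6-(2-oxononyl)benzoate 10 (not isolated)
Conditions: KOH (1.05 equiv), EtOH/H2O, 50 °C; evaporate; allyl bromide, DMF, rt
Reagents that add atoms: potassium hydroxide, [K+].[OH-]; allyl bromide, C=CCBr
Why: Hydroxide opens the enol lactone by acyl substitution (lactone saponification) and the freed enolate is protonated to the ketone so the opening does not reverse; the carboxylate is then alkylated at oxygen by SN2 on allyl bromide, where crowding at the carboxyl does not matter and the free keto acid, which could re-close, is never handled.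

**Step 5**
Reactants: 11 allyl 2-(benzyloxy)-4-methoxy-6-(2-oxononyl)benzoate
Product: 12 allyl 2-(benzyloxy)-6-[(2-heptyl-1,3-dioxolan-2-yl)methyl]-4-methoxybenzoate
Conditions: (TMSOCH2)2, TMSOTf (cat.), CH2Cl2, −78 to −20 °C; pyridine quench
Reagents that add atoms: 1,2-bis(trimethylsilyloxy)ethane, C[Si](C)(C)OCCO[Si](C)(C)C
Why: Noyori ketalisation, in which TMSOTf activates the unhindered ketone towards the bis-silyl ether and loss of hexamethyldisiloxane drives dioxolane formation at low temperature in an aprotic medium, so the allyl ester and benzyl ether stay inert and the keto ester is not pushed back to the isocoumarin.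

**Step 6**
Reactants: 12 allyl 2-(benzyloxy)-6-[(2-heptyl-1,3-dioxolan-2-yl)methyl]-4-methoxybenzoate
Product: 13 2-(benzyloxy)-6-[(2-heptyl-1,3-dioxolan-2-yl)methyl]-4-methoxybenzoic acid
Conditions: Pd(PPh3)4 (cat.), morpholine, THF, rt; pH 5 buffer work-up, used directly
Reagents that add atoms: none
Why: Tsuji–Trost deallylation, in which zerovalent palladium ionises the allyl ester to a pi-allyl complex and the carboxylate and morpholine captures the allyl group; the bond cleaved is O–allyl, so the hindered carboxyl is freed without acid or strong base that would endanger the ketal or the benzyl ether.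

**Step 7**
Reactants: 14 orsellinic acid (2,4-dihydroxy-6-methylbenzoic acid)
Product: 15 benzyl 2,4-dihydroxy-6-methylbenzoate
Conditions: BnBr (1.0 equiv), KHCO3, DMF, rt
Reagents that add atoms: benzyl bromide, BrCc1ccccc1
Why: Bicarbonate deprotonates only the carboxylic acid, whose carboxylate is benzylated by SN2, and room temperature avoids both decarboxylation of this electron-rich acid and alkylation of the phenols.

**Step 8**
Reactants: 13 2-(benzyloxy)-6-[(2-heptyl-1,3-dioxolan-2-yl)methyl]-4-methoxybenzoic acid; 15 benzyl 2,4-dihydroxy-6-methylbenzoate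
Product: 16 benzyl 4-({2-(benzyloxy)-6-[(2-heptyl-1,3-dioxolan-2-yl)methyl]-4-methoxybenzoyl}oxy)-2-hydroxy-6-methylbenzoate
Conditions: DCC, DMAP, CH2Cl2, 0 °C to rt
Reagents that add atoms: none
Why: Steglich esterification, in which DMAP relays the O-acylisourea as an acylpyridinium ion to the free and more acidic 4-hydroxyl of 15 while the 2-hydroxyl is held in a hydrogen bond to the ester carbonyl, and the dioxolane keeps the chain ketone from capturing the activated carboxyl as an enol lactone.

**Step 9**
Reactants: 16 benzyl 4-({2-(benzyloxy)-6-[(2-heptyl-1,3-dioxolan-2-yl)methyl]-4-methoxybenzoyl}oxy)-2-hydroxy-6-methylbenzoate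
Product: 17 benzyl 4-{[2-(benzyloxy)-4-methoxy-6-(2-oxononyl)benzoyl]oxy}-2-hydroxy-6-methylbenzoate
Conditions: 1 M HCl, THF, rt
Reagents that add atoms: water, O
Why: Acid-catalysed ketal hydrolysis through the oxocarbenium ion returns the ketone, and dilute acid at room temperature should leave the aryl ester, the benzyl ester and the benzyl ether untouched provided the reaction is stopped at full conversion.

**Step 10**
Reactants: 17 benzyl 4-{[2-(benzyloxy)-4-methoxy-6-(2-oxononyl)benzoyl]oxy}-2-hydroxy-6-methylbenzoate
Product: 18 2-hydroxy-4-{[2-hydroxy-4-methoxy-6-(2-oxononyl)benzoyl]oxy}-6-methylbenzoic acid (CNP0320117.0)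
Conditions: H2 (1 atm), 10% Pd/C, EtOAc, rt
Reagents that add atoms: none
Why: Hydrogenolysis over palladium on carbon cleaves the O–benzyl bonds of the aryl benzyl ether and the benzyl ester under neutral conditions, which spare the aryl ester, the ketone and the arenes and avoid any acid or base that could close the keto depside to an isocoumarin.

**Compound list**
1 | 2-hydroxy-4-methoxybenzoic acid | COc1ccc(C(=O)O)c(O)c1 | starting material
2 | benzyl 2-(benzyloxy)-4-methoxybenzoate | COc1ccc(C(=O)OCc2ccccc2)c(OCc2ccccc2)c1 | intermediate (not isolated)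
3 | 2-(benzyloxy)-4-methoxybenzoic acid | COc1ccc(C(=O)O)c(OCc2ccccc2)c1 | intermediate
4 | trimethylsulfoxonium iodide | C[S+](C)(C)=O.[I-] | starting material
5 | octanoyl chloride | CCCCCCCC(Cl)=O | starting material
6 | dimethylsulfoxonium methylide | C=S(C)(C)=O | intermediate (not isolated)
7 | 1-[dimethyl(oxo)-λ6-sulfanylidene]nonan-2-one | CCCCCCCC(=O)C=S(C)(C)=O | intermediate
8 | 2-(benzyloxy)-4-methoxy-6-(2-oxononyl)benzoic acid | CCCCCCCC(=O)Cc1cc(OC)cc(OCc2ccccc2)c1C(=O)O | intermediate (not isolated)
9 | 8-(benzyloxy)-3-heptyl-6-methoxy-1H-isochromen-1-one | CCCCCCCc1cc2cc(OC)cc(OCc3ccccc3)c2c(=O)o1 | intermediate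
10 | potassium 2-(benzyloxy)-4-methoxy-6-(2-oxononyl)benzoate | CCCCCCCC(=O)Cc1cc(OC)cc(OCc2ccccc2)c1C(=O)[O-].[K+] | intermediate (not isolated)
11 | allyl 2-(benzyloxy)-4-methoxy-6-(2-oxononyl)benzoate | CCCCCCCC(=O)Cc1cc(OC)cc(OCc2ccccc2)c1C(=O)OCC=C | intermediate
12 | allyl 2-(benzyloxy)-6-[(2-heptyl-1,3-dioxolan-2-yl)methyl]-4-methoxybenzoate | CCCCCCCC1(Cc2cc(OC)cc(OCc3ccccc3)c2C(=O)OCC=C)OCCO1 | intermediate
13 | 2-(benzyloxy)-6-[(2-heptyl-1,3-dioxolan-2-yl)methyl]-4-methoxybenzoic acid | CCCCCCCC1(Cc2cc(OC)cc(OCc3ccccc3)c2C(=O)O)OCCO1 | intermediate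
14 | orsellinic acid (2,4-dihydroxy-6-methylbenzoic acid) | Cc1cc(O)cc(O)c1C(=O)O | starting material
15 | benzyl 2,4-dihydroxy-6-methylbenzoate | Cc1cc(O)cc(O)c1C(=O)OCc1ccccc1 | intermediate
16 | benzyl 4-({2-(benzyloxy)-6-[(2-heptyl-1,3-dioxolan-2-yl)methyl]-4-methoxybenzoyl}oxy)-2-hydroxy-6-methylbenzoate | CCCCCCCC1(Cc2cc(OC)cc(OCc3ccccc3)c2C(=O)Oc2cc(C)c(C(=O)OCc3ccccc3)c(O)c2)OCCO1 | intermediate
17 | benzyl 4-{[2-(benzyloxy)-4-methoxy-6-(2-oxononyl)benzoyl]oxy}-2-hydroxy-6-methylbenzoate | CCCCCCCC(=O)Cc1cc(OC)cc(OCc2ccccc2)c1C(=O)Oc1cc(C)c(C(=O)OCc2ccccc2)c(O)c1 | intermediate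
18 | 2-hydroxy-4-{[2-hydroxy-4-methoxy-6-(2-oxononyl)benzoyl]oxy}-6-methylbenzoic acid | CCCCCCCC(=O)Cc1cc(OC)cc(O)c1C(=O)Oc1cc(C)c(C(=O)O)c(O)c1 | target

**Step count**
Total: 10 steps. Longest linear sequence: 8 steps (steps 1, 3, 4, 5, 6, 8, 9, 10).

**Steps most likely to fail**

Step 3. The carboxylate is a weak director here: the ortho benzyloxy group turns it out of the ring plane and C6 is meta to both alkoxy groups. C–H cleavage may therefore be slower than protonation and decay of the ylide, and conversion may stall. The fallback sets out from acid 3 and exchanges the directing group for a stronger one. Condensation with O-methylhydroxylamine hydrochloride (EDC·HCl, Et3N, CH2Cl2) should give 2-(benzyloxy)-N,4-dimethoxybenzamide F1. Under [Cp*RhCl2]2/AgSbF6 with pivalic acid in HFIP, F1 and ylide 7 should undergo the same C6–H acylmethylation. The amide oxygen then closes onto the ketone, and hydrolysis of the resulting imidate expels O-methylhydroxylamine. The route is rejoined at isocoumarin 9.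

Step 8. Acyl transfer from the doubly ortho-substituted O-acylisourea may be slower than its rearrangement to the N-acylurea, and part of the acylation may go to the 2-hydroxyl. The fallback sets out from acid 13 and separates activation from coupling. 1-Chloro-N,N,2-trimethylprop-1-en-1-amine in CH2Cl2 at 0 °C releases no acid, so the ketal is safe, and should give 2-(benzyloxy)-6-[(2-heptyl-1,3-dioxolan-2-yl)methyl]-4-methoxybenzoyl chloride F2. This is added to the potassium 4-phenoxide of 15 (KOtBu, 1 equiv, THF, −20 °C; the hydroxyl para to the ester is the more acidic one). The route is rejoined at ester 16.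

Step 5. The silyl-activated ketone may be captured by the neighbouring ester carbonyl oxygen instead of the diol ether, with loss of the allyl group and return to the isocoumarin, or ketal formation may stay incomplete. The fallback gives up ketone protection and uses the free ortho-hydroxy acid, whose carbodiimide coupling needs no base. It sets out from keto ester 11. The allyl group is removed (Pd(PPh3)4, morpholine, THF) and keto acid 8 is isolated from a cold buffered work-up. Hydrogenolysis of its benzyl ether (H2, 10% Pd/C, EtOAc) should give 2-hydroxy-4-methoxy-6-(2-oxononyl)benzoic acid F3. Coupling with 15 by DCC alone in toluene at room temperature, neutral conditions under which the ketone is not enolised, should give benzyl 2-hydroxy-4-{[2-hydroxy-4-methoxy-6-(2-oxononyl)benzoyl]oxy}-6-methylbenzoate F4. Hydrogenolysis of the benzyl ester (H2, 10% Pd/C, EtOAc) rejoins the route at target 18.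

**Further compounds**
F1 | step 3 | 2-(benzyloxy)-N,4-dimethoxybenzamide | CONC(=O)c1ccc(OC)cc1OCc1ccccc1
F2 | step 8 | 2-(benzyloxy)-6-[(2-heptyl-1,3-dioxolan-2-yl)methyl]-4-methoxybenzoyl chloride | CCCCCCCC1(Cc2cc(OC)cc(OCc3ccccc3)c2C(Cl)=O)OCCO1
F3 | step 5 | 2-hydroxy-4-methoxy-6-(2-oxononyl)benzoic acid | CCCCCCCC(=O)Cc1cc(OC)cc(O)c1C(=O)O
F4 | step 5 | benzyl 2-hydroxy-4-{[2-hydroxy-4-methoxy-6-(2-oxononyl)benzoyl]oxy}-6-methylbenzoate | CCCCCCCC(=O)Cc1cc(OC)cc(O)c1C(=O)Oc1cc(C)c(C(=O)OCc2ccccc2)c(O)c1
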